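**Plan**

- Labels (target numbering): pyran O1, C2 (aryl), C3, C4 (OH), C5, C6 (arylethyl); side chain on C3: C1' (methine), C2', C3' (carbinol); styrene Ca (on C1')=Cb.
- Retrosynthesis: cut O1–C2 (benzylic cycloetherification), Ca=Cb (olefination) and C2–aryl (Grignard). Ca and C6, the two ends of the path Ca–C1'–C3–C4–C5–C6, are then both carbonyl carbons, so they are rejoined as a Ca=C6 alkene. That places C1', C3 and C4 in one cyclohexene, which a Diels–Alder reaction cuts at C3–C1' and C4–C5.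
- Forward: one 3-arylpropanal gives both the (S)-homoallyl silyl ether and the arylbutyne; enyne cross-metathesis joins them to the diene; the cycloaddition closes the temporary carbocycle; after C2 arylation, ozonolysis opens it again; the styrene is added; the pyran closes last; desilylation ends the route.
- Stereochemistry: C3' from a Brown allylation; C3, C4 and C1' from the catalyst-controlled endo Diels–Alder reaction of an E diene and an E dienophile; C6 from a C4-hydroxyl-directed syn reduction; C2 from the thermodynamically controlled ring closure.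

Key step: step 8

Abbreviations: TBS = tert-butyldimethylsilyl, TES = triethylsilyl, Ar = 4-(TBS-oxy)phenyl. Open-chain intermediates are named as 1,7-diarylheptanes whose C1 is the benzylic carbon labelled C2.

Assumption: the oxazaborolidinium catalyst follows its usual formyl C–H···O binding model, by which the (R)-enantiomer leaves the Si face of C3 of the dienophile open; both catalyst antipodes are available, so a reversed sense would be corrected by exchanging the catalyst.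

**Route**

Step 1
Reactants: 1 methyl 3-(4-hydroxyphenyl)propanoate
Product: 2 methyl 3-Ar-propanoate
Conditions: TBSCl, imidazole, DMF, rt
Reagents that add atoms: tert-butyldimethylsilyl chloride CC(C)(C)[Si](C)(C)Cl
Why: Imidazole-promoted silylation masks the acidic phenol before the hydride and organometallic steps.

Step 2
Reactants: 2 methyl 3-Ar-propanoate
Product: 3 3-Ar-propanal
Conditions: (i-Bu)2AlH (1.1 equiv), CH2Cl2, −78 °C; MeOH, then aq. KNaC4H4O6
Reagents that add atoms: none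
Why: Partial ester reduction with (i-Bu)2AlH at low temperature stops at the aluminium hemiacetal, which releases the aldehyde only on work-up.

Step 3
Reactants: 3 3-Ar-propanal
Product: 4 (3S)-1-Ar-hex-5-en-3-ol
Conditions: (+)-Ipc2BOMe, CH2=CHCH2MgBr, Et2O, 0 °C to rt; 3, −78 °C; NaBO3·4H2O, THF/H2O, rt
Reagents that add atoms: allylmagnesium bromide C=CC[Mg]Br
Why: In this Brown allylation the borane derived from (−)-α-pinene delivers the allyl group through a chair-like six-membered transition state to the Re face of the aldehyde, which sets C3' as S, and the mild perborate work-up spares the aryl silyl ether.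

Step 4
Reactants: 4 (3S)-1-Ar-hex-5-en-3-ol
Product: 5 (3S)-3-(TBS-oxy)-1-Ar-hex-5-ene
Conditions: TBSCl, imidazole, DMF, rt
Reagents that add atoms: tert-butyldimethylsilyl chloride CC(C)(C)[Si](C)(C)Cl
Why: Silyl ether formation protects the C3' carbinol as a group that survives every later step and leaves with the phenol silyl groups at the end.

Step 5
Reactants: 3 3-Ar-propanal
Product: 6 4-Ar-but-1-yne
Conditions: Me3SiCHN2, LiN(i-Pr)2, THF, −78 °C; 3, −78 °C to rt; aq. NH4Cl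
Reagents that add atoms: (trimethylsilyl)diazomethane C[Si](C)(C)C=[N+]=[N-]
Why: In this Colvin rearrangement the lithiated silyldiazomethane adds to the aldehyde, Peterson-type loss of silanolate and loss of N2 give an alkylidene carbene, and its 1,2-hydride shift gives the terminal alkyne without the protic base that would cleave the aryl silyl ether.

Step 6
Reactants: 5 (3S)-3-(TBS-oxy)-1-Ar-hex-5-ene; 6 4-Ar-but-1-yne
Product: 8 (3S,5E)-3-(TBS-oxy)-7-methylidene-1,9-bis(Ar)non-5-ene, via 2-substituted butadiene 7 (not isolated)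
Conditions: RuCl2(=CHPh)(H2IMes)(PCy3) (second-generation Grubbs catalyst, 8 mol%), ethylene (1 atm), 5 (2 equiv), CH2Cl2, rt to 40 °C
Reagents that add atoms: ethylene C=C
Why: In this tandem enyne metathesis/cross-metathesis, ethylene first turns the alkyne into butadiene 7, whose monosubstituted vinyl group then exchanges with 5 under reversible conditions that should favour the E-1,3-disubstituted diene.

Step 7
Reactants: 9 1,1,3,3-tetramethoxypropane
Product: 11 (E)-3-oxoprop-1-en-1-yl benzoate [(E)-3-benzoyloxyacrolein], via sodium 3-oxoprop-1-en-1-olate 10 (not isolated)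
Conditions: 1 M HCl, H2O, rt; NaOH to pH 10, evaporate; PhCOCl, THF, 0 °C to rt
Reagents that add atoms: water O; benzoyl chloride O=C(Cl)c1ccccc1
Why: Acetal hydrolysis gives malonaldehyde, and O-acylation of its sodium enolate gives the conjugated E enol benzoate.

Step 8
Reactants: 8 (3S,5E)-3-(TBS-oxy)-7-methylidene-1,9-bis(Ar)non-5-ene; 11 (E)-3-oxoprop-1-en-1-yl benzoate
Product: 12 (1S,2S,3S)-2-formyl-5-(2-Ar-ethyl)-3-[(2S)-2-(TBS-oxy)-4-Ar-butyl]cyclohex-4-en-1-yl benzoate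
Conditions: (R)-3,3-diphenyl-1-(o-tolyl)tetrahydropyrrolo[1,2-c][1,3,2]oxazaborole C24H24BNO (20 mol%), HN(SO2CF3)2 (18 mol%), 11 (1.5 equiv), CH2Cl2, −78 to −40 °C; pH 7 buffer
Reagents that add atoms: none
Why: Proposed new method: the protonated oxazaborolidine binds the formyl oxygen of 11 at boron, with the formyl C–H held against the ring oxygen so that the s-trans enal lies over one phenyl group, and this lowers the LUMO enough for 8 to add in a concerted but asynchronous [4+2] cycloaddition in which the C4–C5 bond runs ahead of C3–C1'; the closest known reaction type is the oxazaborolidinium-catalysed enantioselective Diels–Alder reaction of simple α,β-enals with acyclic dienes, which has not been shown for a β-acyloxy enal, a vinylogous mixed anhydride that is both a weaker dienophile and a potential acyl donor. The temporary cyclohexene (C3, C4, C5, C6, Ca, C1') is closed by this intermolecular suprafacial [4+2] cycloaddition, both of its new ring bonds forming in the same step. C3 is set by the catalyst, whose (R) form should shield the Re face of C3 and leave the Si face to the diene; C4 follows from the E geometry of 11, which keeps the benzoate trans to the formyl group; C1' follows from the endo approach of the boron-bound formyl group together with the E geometry of the C1'=Ca bond, which puts C2' cis to the formyl group. Three selectivities are needed: regiochemistry (C1' to C3, C5 to C4), secured because the alkyl groups on C1' and C6 both raise the HOMO coefficient at C5 while the LUMO coefficient of the bound enal is largest at C4; endo topicity, secured by the secondary overlap of the activated formyl group; and one dienophile face, secured by the catalyst and not by the remote C3' centre, which only makes a wrong-face adduct a separable diastereomer.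

Step 9
Reactants: 12 (1S,2S,3S)-2-formyl-5-(2-Ar-ethyl)-3-[(2S)-2-(TBS-oxy)-4-Ar-butyl]cyclohex-4-en-1-yl benzoate; 13 (4-bromophenoxy)(tert-butyl)dimethylsilane
Product: 16 (1S,2S,3S)-2-[hydroxy(Ar)methyl]-5-(2-Ar-ethyl)-3-[(2S)-2-(TBS-oxy)-4-Ar-butyl]cyclohex-4-en-1-ol (both C2 carbinol epimers), via arylmagnesium bromide 14 (not isolated), via benzoate carbinol 15 (not isolated)
Conditions: 13, Mg, THF, rt; 12, THF, −78 °C; (i-Bu)2AlH, −78 to −40 °C; aq. KNaC4H4O6
Reagents that add atoms: none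
Why: Grignard 1,2-addition to the aldehyde at −78 °C should outrun attack on the benzoate and β-elimination, and (i-Bu)2AlH then cleaves the benzoate reductively in the same flask; C2 is deliberately formed without control because step 18 re-sets it under thermodynamic control.

Step 10
Reactants: 16 (1S,2S,3S)-2-[hydroxy(Ar)methyl]-5-(2-Ar-ethyl)-3-[(2S)-2-(TBS-oxy)-4-Ar-butyl]cyclohex-4-en-1-ol (both C2 epimers)
Product: 17 (1S,2S,3S)-1-(TES-oxy)-2-[(TES-oxy)(Ar)methyl]-5-(2-Ar-ethyl)-3-[(2S)-2-(TBS-oxy)-4-Ar-butyl]cyclohex-4-ene (both C2 epimers)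
Conditions: Et3SiOTf, 2,6-lutidine, CH2Cl2, −78 to 0 °C
Reagents that add atoms: triethylsilyl trifluoromethanesulfonate CC[Si](CC)(CC)OS(=O)(=O)C(F)(F)F
Why: Silylation of both hydroxyls with the reactive triflate prevents lactol and hemiketal formation after ring cleavage and installs groups that can later be removed in the presence of TBS ethers.

Step 11
Reactants: 17 (1S,2S,3S)-1-(TES-oxy)-2-[(TES-oxy)(Ar)methyl]-5-(2-Ar-ethyl)-3-[(2S)-2-(TBS-oxy)-4-Ar-butyl]cyclohex-4-ene (both C2 epimers)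
Product: 19 (2S,3S)-1,3-bis(TES-oxy)-1,7-bis(Ar)-2-[(2R,4S)-4-(TBS-oxy)-1-oxo-6-Ar-hexan-2-yl]heptan-5-one (both C1 epimers), via secondary ozonide 18 (not isolated)
Conditions: O3, CH2Cl2, −78 °C (Sudan Red 7B end point); PPh3, −78 °C to rt
Reagents that add atoms: ozone [O-][O+]=O
Why: Ozonolysis with reductive work-up cleaves the only C=C bond, a trisubstituted alkene that reacts far faster than the aryl silyl ethers, and gives the C6 ketone and the Ca aldehyde at the 1,6-related carbons.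

Step 12
Reactants: 20 4-(TBS-oxy)benzaldehyde
Product: 21 [4-(TBS-oxy)phenyl]methanol
Conditions: NaBH4, THF/EtOH, 0 °C
Reagents that add atoms: none
Why: Borohydride reduction of the aromatic aldehyde is fast at 0 °C and leaves the aryl silyl ether untouched.

Step 13
Reactants: 21 [4-(TBS-oxy)phenyl]methanol
Product: 22 5-{[4-(TBS-oxy)benzyl]sulfanyl}-1-phenyl-1H-tetrazole
Conditions: 1-phenyl-1H-tetrazole-5-thiol, PPh3, i-PrO2CN=NCO2i-Pr, THF, 0 °C to rt
Reagents that add atoms: 1-phenyl-1H-tetrazole-5-thiol Sc1nnnn1-c1ccccc1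
Why: In this Mitsunobu thioetherification the acidic tetrazolethiol displaces the activated primary benzylic oxyphosphonium group under neutral conditions.

Step 14
Reactants: 22 5-{[4-(TBS-oxy)benzyl]sulfanyl}-1-phenyl-1H-tetrazole
Product: 23 5-{[4-(TBS-oxy)benzyl]sulfonyl}-1-phenyl-1H-tetrazole
Conditions: (NH4)6Mo7O24·4H2O (10 mol%), 30% H2O2, EtOH, 0 °C to rt
Reagents that add atoms: hydrogen peroxide OO
Why: Molybdate-catalysed peroxide oxidation carries the electron-poor sulfide through the sulfoxide to the sulfone in a near-neutral medium.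

Step 15
Reactants: 19 (2S,3S)-1,3-bis(TES-oxy)-1,7-bis(Ar)-2-[(2R,4S)-4-(TBS-oxy)-1-oxo-6-Ar-hexan-2-yl]heptan-5-one (both C1 epimers); 23 5-{[4-(TBS-oxy)benzyl]sulfonyl}-1-phenyl-1H-tetrazole
Product: 25 (2S,3S)-1,3-bis(TES-oxy)-1,7-bis(Ar)-2-[(1E,3S,5S)-5-(TBS-oxy)-1,7-bis(Ar)hept-1-en-3-yl]heptan-5-one (both C1 epimers), via potassium sulfonyl carbanion 24 (not isolated)
Conditions: 23, KN(SiMe3)2, THF, −78 °C; 19, −78 °C to rt; aq. NH4Cl
Reagents that add atoms: none
Why: In this Julia–Kocienski olefination the pre-formed, weakly basic sulfonyl carbanion should add to the aldehyde faster than to the ketone or than it deprotonates C1', and Smiles rearrangement with loss of SO2 and tetrazolonate should give the E styrene favoured by the potassium counter-ion and the α-branched aldehyde.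

Step 16
Reactants: 25 (2S,3S)-1,3-bis(TES-oxy)-1,7-bis(Ar)-2-[(1E,3S,5S)-5-(TBS-oxy)-1,7-bis(Ar)hept-1-en-3-yl]heptan-5-one (both C1 epimers)
Product: 26 (2S,3S)-1,3-dihydroxy-1,7-bis(Ar)-2-[(1E,3S,5S)-5-(TBS-oxy)-1,7-bis(Ar)hept-1-en-3-yl]heptan-5-one (both C1 epimers; in equilibrium with its cyclic hemiketals)
Conditions: HF·pyridine, pyridine, THF, 0 °C
Reagents that add atoms: none
Why: In this selective desilylation, buffered acidic fluoride cleaves the two secondary triethylsilyl ethers much faster than the secondary alkyl and the aryl TBS ethers.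

Step 17
Reactants: 26 (2S,3S)-1,3-dihydroxy-1,7-bis(Ar)-2-[(1E,3S,5S)-5-(TBS-oxy)-1,7-bis(Ar)hept-1-en-3-yl]heptan-5-one (both C1 epimers)
Product: 28 (2S,3S,5S)-1,7-bis(Ar)-2-[(1E,3S,5S)-5-(TBS-oxy)-1,7-bis(Ar)hept-1-en-3-yl]heptane-1,3,5-triol (both C1 epimers), via diethylboron chelate 27 (not isolated)
Conditions: Et2BOMe (2.2 equiv), THF/MeOH 4:1, −78 °C; NaBH4, −78 to −40 °C; AcOH, MeOH co-evaporation
Reagents that add atoms: none
Why: In this Narasaka–Prasad reduction the diethylboron chelate between the C4 oxygen and the C6 ketone adopts a half-chair with C3 equatorial and external hydride adds axially, which gives the 4,6-syn diol and so sets C6 as S.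

Step 18
Reactants: 28 (2S,3S,5S)-1,7-bis(Ar)-2-[(1E,3S,5S)-5-(TBS-oxy)-1,7-bis(Ar)hept-1-en-3-yl]heptane-1,3,5-triol (both C1 epimers)
Product: 29 (2S,3S,4S,6S)-2-Ar-6-(2-Ar-ethyl)-3-[(1E,3S,5S)-5-(TBS-oxy)-1,7-bis(Ar)hept-1-en-3-yl]oxan-4-ol
Conditions: camphorsulfonic acid (10 mol%), 4 Å molecular sieves, CH2Cl2, 0 °C to rt
Reagents that add atoms: none
Why: In this acid-catalysed dehydrative cycloetherification (intramolecular SN1 substitution at the benzylic carbon) both C2 epimers ionise to the same p-silyloxybenzyl cation, the C6 hydroxyl closes the six-membered ring, and reversible re-ionisation of the benzylic ether should funnel the material to the isomer with the C2 aryl, C3 and C6 substituents all equatorial, which sets C2 as S.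

Step 19
Reactants: 29 (2S,3S,4S,6S)-2-Ar-6-(2-Ar-ethyl)-3-[(1E,3S,5S)-5-(TBS-oxy)-1,7-bis(Ar)hept-1-en-3-yl]oxan-4-ol
Product: 30 blepharocalyxin C, (2S,3S,4S,6S)-3-[(1E,3S,5S)-5-hydroxy-1,7-bis(4-hydroxyphenyl)hept-1-en-3-yl]-2-(4-hydroxyphenyl)-6-[2-(4-hydroxyphenyl)ethyl]oxan-4-ol
Conditions: Bu4NF, AcOH, THF, 0 °C to rt
Reagents that add atoms: none
Why: Fluoride-induced desilylation buffered with acetic acid removes all five TBS groups without exposing the phenols and the p-hydroxystyrene to strong base, and any base-induced opening at C2 through a quinone methide would return to the same thermodynamic isomer.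

**Compound list**

1 | methyl 3-(4-hydroxyphenyl)propanoate | COC(=O)CCc1ccc(O)cc1 | starting material
2 | methyl 3-Ar-propanoate | COC(=O)CCc1ccc(O[Si](C)(C)C(C)(C)C)cc1 | intermediate
3 | 3-Ar-propanal | O=CCCc1ccc(O[Si](C)(C)C(C)(C)C)cc1 | intermediate
4 | (3S)-1-Ar-hex-5-en-3-ol | C=CC[C@@H](O)CCc1ccc(O[Si](C)(C)C(C)(C)C)cc1 | intermediate
5 | (3S)-3-(TBS-oxy)-1-Ar-hex-5-ene | C=CC[C@@H](O[Si](C)(C)C(C)(C)C)CCc1ccc(O[Si](C)(C)C(C)(C)C)cc1 | intermediate
6 | 4-Ar-but-1-yne | C#CCCc1ccc(O[Si](C)(C)C(C)(C)C)cc1 | intermediate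
7 | 2-(2-Ar-ethyl)buta-1,3-diene (not isolated) | C=CC(=C)CCc1ccc(O[Si](C)(C)C(C)(C)C)cc1 | intermediate
8 | (3S,5E)-3-(TBS-oxy)-7-methylidene-1,9-bis(Ar)non-5-ene (diene C5H2=C6–Ca=C1') | C=C(CCc1ccc(O[Si](C)(C)C(C)(C)C)cc1)/C=C/C[C@@H](O[Si](C)(C)C(C)(C)C)CCc1ccc(O[Si](C)(C)C(C)(C)C)cc1 | intermediate
9 | 1,1,3,3-tetramethoxypropane | COC(CC(OC)OC)OC | starting material
10 | sodium (E)-3-oxoprop-1-en-1-olate (not isolated) | [Na+].[O-]/C=C/C=O | intermediate
11 | (E)-3-oxoprop-1-en-1-yl benzoate | O=C/C=C/OC(=O)c1ccccc1 | intermediate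
12 | (1S,2S,3S)-2-formyl-5-(2-Ar-ethyl)-3-[(2S)-2-(TBS-oxy)-4-Ar-butyl]cyclohex-4-en-1-yl benzoate | O=C[C@@H]1[C@@H](OC(=O)c2ccccc2)CC(CCc2ccc(O[Si](C)(C)C(C)(C)C)cc2)=C[C@@H]1C[C@@H](O[Si](C)(C)C(C)(C)C)CCc1ccc(O[Si](C)(C)C(C)(C)C)cc1 | intermediate
13 | (4-bromophenoxy)(tert-butyl)dimethylsilane | Brc1ccc(O[Si](C)(C)C(C)(C)C)cc1 | starting material
14 | [4-(TBS-oxy)phenyl]magnesium bromide (not isolated) | Br[Mg]c1ccc(O[Si](C)(C)C(C)(C)C)cc1 | intermediate
15 | C2 aryl carbinol of 12 with the C4 benzoate retained, both C2 epimers (not isolated) | OC(c1ccc(O[Si](C)(C)C(C)(C)C)cc1)[C@@H]1[C@@H](OC(=O)c2ccccc2)CC(CCc2ccc(O[Si](C)(C)C(C)(C)C)cc2)=C[C@@H]1C[C@@H](O[Si](C)(C)C(C)(C)C)CCc1ccc(O[Si](C)(C)C(C)(C)C)cc1 | intermediate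
16 | (1S,2S,3S)-2-[hydroxy(Ar)methyl]-5-(2-Ar-ethyl)-3-[(2S)-2-(TBS-oxy)-4-Ar-butyl]cyclohex-4-en-1-ol, both C2 epimers | OC(c1ccc(O[Si](C)(C)C(C)(C)C)cc1)[C@@H]1[C@@H](O)CC(CCc2ccc(O[Si](C)(C)C(C)(C)C)cc2)=C[C@@H]1C[C@@H](O[Si](C)(C)C(C)(C)C)CCc1ccc(O[Si](C)(C)C(C)(C)C)cc1 | intermediate
17 | (1S,2S,3S)-1-(TES-oxy)-2-[(TES-oxy)(Ar)methyl]-5-(2-Ar-ethyl)-3-[(2S)-2-(TBS-oxy)-4-Ar-butyl]cyclohex-4-ene, both C2 epimers | CC[Si](CC)(CC)OC(c1ccc(O[Si](C)(C)C(C)(C)C)cc1)[C@@H]1[C@@H](O[Si](CC)(CC)CC)CC(CCc2ccc(O[Si](C)(C)C(C)(C)C)cc2)=C[C@@H]1C[C@@H](O[Si](C)(C)C(C)(C)C)CCc1ccc(O[Si](C)(C)C(C)(C)C)cc1 | intermediate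
18 | secondary ozonide (1,2,4-trioxolane across C6 and Ca) of 17 (not isolated) | CC[Si](CC)(CC)OC(c1ccc(O[Si](C)(C)C(C)(C)C)cc1)[C@@H]1[C@@H](O[Si](CC)(CC)CC)CC2(CCc3ccc(O[Si](C)(C)C(C)(C)C)cc3)OOC(O2)[C@@H]1C[C@@H](O[Si](C)(C)C(C)(C)C)CCc1ccc(O[Si](C)(C)C(C)(C)C)cc1 | intermediate
19 | (2S,3S)-1,3-bis(TES-oxy)-1,7-bis(Ar)-2-[(2R,4S)-4-(TBS-oxy)-1-oxo-6-Ar-hexan-2-yl]heptan-5-one, both C1 epimers (C6 ketone, Ca aldehyde) | CC[Si](CC)(CC)OC(c1ccc(O[Si](C)(C)C(C)(C)C)cc1)[C@H]([C@@H](O[Si](CC)(CC)CC)CC(=O)CCc1ccc(O[Si](C)(C)C(C)(C)C)cc1)[C@H](C=O)C[C@@H](O[Si](C)(C)C(C)(C)C)CCc1ccc(O[Si](C)(C)C(C)(C)C)cc1 | intermediate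
20 | 4-(TBS-oxy)benzaldehyde | O=Cc1ccc(O[Si](C)(C)C(C)(C)C)cc1 | starting material
21 | [4-(TBS-oxy)phenyl]methanol | OCc1ccc(O[Si](C)(C)C(C)(C)C)cc1 | intermediate
22 | 5-{[4-(TBS-oxy)benzyl]sulfanyl}-1-phenyl-1H-tetrazole | CC(C)(C)[Si](C)(C)Oc1ccc(CSc2nnnn2-c2ccccc2)cc1 | intermediate
23 | 5-{[4-(TBS-oxy)benzyl]sulfonyl}-1-phenyl-1H-tetrazole | CC(C)(C)[Si](C)(C)Oc1ccc(CS(=O)(=O)c2nnnn2-c2ccccc2)cc1 | intermediate
24 | potassium salt of the benzylic carbanion of 23 (not isolated) | [K+].CC(C)(C)[Si](C)(C)Oc1ccc([CH-]S(=O)(=O)c2nnnn2-c2ccccc2)cc1 | intermediate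
25 | (2S,3S)-1,3-bis(TES-oxy)-1,7-bis(Ar)-2-[(1E,3S,5S)-5-(TBS-oxy)-1,7-bis(Ar)hept-1-en-3-yl]heptan-5-one, both C1 epimers | CC[Si](CC)(CC)OC(c1ccc(O[Si](C)(C)C(C)(C)C)cc1)[C@H]([C@@H](O[Si](CC)(CC)CC)CC(=O)CCc1ccc(O[Si](C)(C)C(C)(C)C)cc1)[C@H](/C=C/c1ccc(O[Si](C)(C)C(C)(C)C)cc1)C[C@@H](O[Si](C)(C)C(C)(C)C)CCc1ccc(O[Si](C)(C)C(C)(C)C)cc1 | intermediate
26 | (2S,3S)-1,3-dihydroxy-1,7-bis(Ar)-2-[(1E,3S,5S)-5-(TBS-oxy)-1,7-bis(Ar)hept-1-en-3-yl]heptan-5-one, both C1 epimers | OC(c1ccc(O[Si](C)(C)C(C)(C)C)cc1)[C@H]([C@@H](O)CC(=O)CCc1ccc(O[Si](C)(C)C(C)(C)C)cc1)[C@H](/C=C/c1ccc(O[Si](C)(C)C(C)(C)C)cc1)C[C@@H](O[Si](C)(C)C(C)(C)C)CCc1ccc(O[Si](C)(C)C(C)(C)C)cc1 | intermediate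
27 | bis(diethylborinate) of 26 with the C4 borinate chelated to the C6 carbonyl (not isolated) | CCB(CC)OC(c1ccc(O[Si](C)(C)C(C)(C)C)cc1)[C@H]([C@@H]1CC(CCc2ccc(O[Si](C)(C)C(C)(C)C)cc2)=[O+][B-](CC)(CC)O1)[C@H](/C=C/c1ccc(O[Si](C)(C)C(C)(C)C)cc1)C[C@@H](O[Si](C)(C)C(C)(C)C)CCc1ccc(O[Si](C)(C)C(C)(C)C)cc1 | intermediate
28 | (2S,3S,5S)-1,7-bis(Ar)-2-[(1E,3S,5S)-5-(TBS-oxy)-1,7-bis(Ar)hept-1-en-3-yl]heptane-1,3,5-triol, both C1 epimers | OC(c1ccc(O[Si](C)(C)C(C)(C)C)cc1)[C@H]([C@@H](O)C[C@@H](O)CCc1ccc(O[Si](C)(C)C(C)(C)C)cc1)[C@H](/C=C/c1ccc(O[Si](C)(C)C(C)(C)C)cc1)C[C@@H](O[Si](C)(C)C(C)(C)C)CCc1ccc(O[Si](C)(C)C(C)(C)C)cc1 | intermediate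
29 | (2S,3S,4S,6S)-2-Ar-6-(2-Ar-ethyl)-3-[(1E,3S,5S)-5-(TBS-oxy)-1,7-bis(Ar)hept-1-en-3-yl]oxan-4-ol | CC(C)(C)[Si](C)(C)Oc1ccc(/C=C/[C@H](C[C@@H](O[Si](C)(C)C(C)(C)C)CCc2ccc(O[Si](C)(C)C(C)(C)C)cc2)[C@@H]2[C@@H](c3ccc(O[Si](C)(C)C(C)(C)C)cc3)O[C@@H](CCc3ccc(O[Si](C)(C)C(C)(C)C)cc3)C[C@@H]2O)cc1 | intermediate
30 | blepharocalyxin C | Oc1ccc(/C=C/[C@H](C[C@@H](O)CCc2ccc(O)cc2)[C@@H]2[C@@H](c3ccc(O)cc3)O[C@@H](CCc3ccc(O)cc3)C[C@@H]2O)cc1 | target

**Step count**

Total: 19 steps. Longest linear sequence: 14 steps (1, 2, 3, 4, 6, 8, 9, 10, 11, 15, 16, 17, 18, 19).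

**Steps most likely to fail**

Step 8. The β-benzoyloxy group may slow the cycloaddition, the vinylogous anhydride may transfer its acyl group to the catalyst, benzoate may be eliminated from the β-acyloxy aldehyde on work-up, and endo or facial selectivity may erode. The adduct should in any case be taken into step 9 at once. Fallback by known chemistry, starting from diene 8: a titanium-catalysed Diels–Alder reaction (TiCl2(O-i-Pr)2 with the tartrate-derived TADDOL antipode that exposes the Si face of C3, 4 Å sieves, toluene) with 3-[(E)-3-(4,4,5,5-tetramethyl-1,3,2-dioxaborolan-2-yl)acryloyl]-1,3-oxazolidin-2-one F1, a documented β-hydroxyacrylate equivalent, should give the boryl imide cycloadduct F2 with the same C3/C4/C1' array. Oxidation of the C–B bond with Me3NO, with retention, would give the β-hydroxy imide F3; Al(CH3)3 with MeNHOMe·HCl the Weinreb amide F4; aryl Grignard 14 the β-hydroxy aryl ketone F5; and NaBH4 the diol 16, where the route is rejoined.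

Step 15. Base may epimerise the α-formyl centre C1', the C5 enolate of the ketone may close onto the Ca aldehyde in an intramolecular aldol reaction, and a benzylic sulfone may give incomplete E selectivity. Fallback from keto-aldehyde 19: a Takai olefination (CrCl2, CHI3, THF, 0 °C), which is not basic and touches only the aldehyde, should give the (E)-vinyl iodide F6. Suzuki–Miyaura coupling with 4-(TBS-oxy)phenylboronic acid (Pd(PPh3)4, K3PO4, THF/H2O, 40 °C) then returns to the route at 25.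

Step 18. The benzylic cation may lose a proton to give the C2=C3 styrene, be captured by the C3' silyl ether oxygen instead of the C6 hydroxyl, or the acid may protonate the electron-rich styrene. Fallback from triol 28: MnO2 in CH2Cl2 should oxidise only the benzylic carbinol to the C2 aryl ketone F7, which is in equilibrium with its hemiketal to the C6 hydroxyl. Reduction of the aryl-stabilised oxocarbenium ion with Et3SiH and BF3·OEt2 (CH2Cl2/MeCN, −40 °C), by axial hydride delivery, then gives 29 directly.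

**Further compounds**

F1 | step 8 | 3-[(E)-3-(4,4,5,5-tetramethyl-1,3,2-dioxaborolan-2-yl)acryloyl]-1,3-oxazolidin-2-one | O=C(/C=C/B1OC(C)(C)C(C)(C)O1)N1CCOC1=O
F2 | step 8 | boryl imide cycloadduct (C3 acyl oxazolidinone, C4 pinacolboryl, configuration as in 12) | O=C(N1CCOC1=O)[C@@H]1[C@@H](B2OC(C)(C)C(C)(C)O2)CC(CCc2ccc(O[Si](C)(C)C(C)(C)C)cc2)=C[C@@H]1C[C@@H](O[Si](C)(C)C(C)(C)C)CCc1ccc(O[Si](C)(C)C(C)(C)C)cc1
F3 | step 8 | β-hydroxy imide (C4 hydroxyl, configuration as in 12) | O=C(N1CCOC1=O)[C@@H]1[C@@H](O)CC(CCc2ccc(O[Si](C)(C)C(C)(C)C)cc2)=C[C@@H]1C[C@@H](O[Si](C)(C)C(C)(C)C)CCc1ccc(O[Si](C)(C)C(C)(C)C)cc1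
F4 | step 8 | β-hydroxy N-methoxy-N-methyl amide (Weinreb amide) | CON(C)C(=O)[C@@H]1[C@@H](O)CC(CCc2ccc(O[Si](C)(C)C(C)(C)C)cc2)=C[C@@H]1C[C@@H](O[Si](C)(C)C(C)(C)C)CCc1ccc(O[Si](C)(C)C(C)(C)C)cc1
F5 | step 8 | β-hydroxy aryl ketone (C2 ketone of 16) | O=C(c1ccc(O[Si](C)(C)C(C)(C)C)cc1)[C@@H]1[C@@H](O)CC(CCc2ccc(O[Si](C)(C)C(C)(C)C)cc2)=C[C@@H]1C[C@@H](O[Si](C)(C)C(C)(C)C)CCc1ccc(O[Si](C)(C)C(C)(C)C)cc1
F6 | step 15 | (E)-vinyl iodide from 19 (Ca=CbHI), both C1 epimers | CC[Si](CC)(CC)OC(c1ccc(O[Si](C)(C)C(C)(C)C)cc1)[C@H]([C@@H](O[Si](CC)(CC)CC)CC(=O)CCc1ccc(O[Si](C)(C)C(C)(C)C)cc1)[C@H](/C=C/I)C[C@@H](O[Si](C)(C)C(C)(C)C)CCc1ccc(O[Si](C)(C)C(C)(C)C)cc1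
F7 | step 18 | C2 aryl ketone of 28 (3,5-dihydroxy ketone) | O=C(c1ccc(O[Si](C)(C)C(C)(C)C)cc1)[C@H]([C@@H](O)C[C@@H](O)CCc1ccc(O[Si](C)(C)C(C)(C)C)cc1)[C@H](/C=C/c1ccc(O[Si](C)(C)C(C)(C)C)cc1)C[C@@H](O[Si](C)(C)C(C)(C)C)CCc1ccc(O[Si](C)(C)C(C)(C)C)cc1
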